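**Retrosynthetic overview**

- Feature: ring B is a 1,2,4-trisubstituted phenol. C1′ carries the CH2CH2 bridge to ring A, C3′ the OH, and C6′ the 4-hydroxybenzyl group (ortho to the bridge, para to the OH). Benzylating a 3-alkylphenol would scatter the benzyl over C2′, C4′ and C6′, so ring B is built with its substituents already in place.
- The C6′ benzyl CH2 is traced back to a diaryl ketone; the derived carbinol is hydrogenolysed in the same operation that removes all O-benzyl groups.
- Ring B is disconnected at C1′–C2′ and C5′–C6′: a [4+2] cycloaddition of Danishefsky's diene onto a ring A-tethered aroyl alkyne, then loss of methanol and of the silyl group, gives the 4-acylphenol.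
- The ynone comes from acyl Sonogashira coupling of a ring A homopropargyl arene with 4-(benzyloxy)benzoyl chloride; the homopropargyl arene comes from the ring A benzylic bromide and lithiated 1-(trimethylsilyl)propyne.
- Ring A is bought as a 4-bromo-3,5-dihydroxybenzoate. Its three nuclear positions are given three different halogens (Br, Cl, I) and are then benzylated one at a time by Negishi couplings in the order C–I, C–Br, C–Cl. Ring B is the only ring formed in the route.

Key step: step 14

Remark: methyl 4-bromo-3,5-dihydroxybenzoate, 4-(benzyloxy)benzyl chloride, 4-(benzyloxy)benzoyl chloride, 1-(trimethylsilyl)propyne and the diene are taken as purchasable. Which of C2 and C6 of ring A carries chlorine and which iodine fixes the structures of the halogenated intermediates but not the outcome, because all three halogens are replaced by the same benzyl group. The transient stereocentres of the cycloadduct and of the carbinol are racemic and both are erased.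

**Route**

Step 1
Reactants: 1 methyl 4-bromo-3,5-dihydroxybenzoate
Product: 2 methyl 4-bromo-3-hydroxy-5-methoxybenzoate
Conditions: MeI (1.0 equiv), K2CO3 (1.0 equiv), DMF, 0 °C → rt; recovered diol recycled
Reagents that add atoms: iodomethane, CI
Why: Williamson mono-O-methylation of the symmetric resorcinol with one equivalent of electrophile should give the mono-ether as the main component of a separable statistical mixture, and placing this on the cheapest compound of the route keeps the loss tolerable.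

Step 2
Reactants: 2 methyl 4-bromo-3-hydroxy-5-methoxybenzoate
Product: 3 methyl 4-bromo-2-chloro-3-hydroxy-5-methoxybenzoate
Conditions: SO2Cl2 (1.05 equiv), (s-Bu)2NH (10 mol %), toluene, 0 °C → rt
Reagents that add atoms: sulfuryl chloride, O=S(=O)(Cl)Cl
Why: Amine-catalysed ortho-chlorination of a phenol, in which the amine-bound chlorinating species is held at the OH by hydrogen bonding and delivers chlorine to the one free ortho position C2 (C4 is blocked by bromine), which is also the less hindered site because the C5 methoxy group turns its methyl toward C6.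

Step 3
Reactants: 3 methyl 4-bromo-2-chloro-3-hydroxy-5-methoxybenzoate
Product: 4 methyl 4-bromo-2-chloro-3-hydroxy-6-iodo-5-methoxybenzoate
Conditions: NIS (1.1 equiv), TsOH·H2O (10 mol %), MeCN, rt, dark
Reagents that add atoms: N-iodosuccinimide, O=C1CCC(=O)N1I
Why: Electrophilic aromatic iodination at the only remaining ring position, which is para to the free OH and ortho to OMe and should therefore still be reactive in spite of the ester and the two halogens.

Step 4
Reactants: 4 methyl 4-bromo-2-chloro-3-hydroxy-6-iodo-5-methoxybenzoate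
Product: 5 methyl 3-(benzyloxy)-4-bromo-2-chloro-6-iodo-5-methoxybenzoate
Conditions: BnBr, K2CO3, DMF, 50 °C, dark
Reagents that add atoms: benzyl bromide, BrCc1ccccc1
Why: Williamson etherification of the acidic 2,6-dihalophenol removes the only acidic proton before the organometallic steps and installs a group that the final hydrogenolysis removes.

Step 5
Reactants: 6 4-(benzyloxy)benzyl chloride
Product: 7 [4-(benzyloxy)benzyl]zinc chloride (titrated THF solution, used as such in steps 6, 7 and 8)
Conditions: Zn dust, LiCl, THF, 25 °C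
Reagents that add atoms: zinc, [Zn]
Why: LiCl-promoted direct insertion of zinc into a benzylic chloride gives the benzylic zinc reagent, and the chloride (not the bromide) keeps Wurtz homocoupling low.

Step 6
Reactants: 5 methyl 3-(benzyloxy)-4-bromo-2-chloro-6-iodo-5-methoxybenzoate; 7 [4-(benzyloxy)benzyl]zinc chloride
Product: 8 methyl 3-(benzyloxy)-6-[4-(benzyloxy)benzyl]-4-bromo-2-chloro-5-methoxybenzoate
Conditions: 7 (1.1 equiv), Pd(PPh3)4 (5 mol %), THF, 25 → 40 °C
Reagents that add atoms: none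
Why: Negishi coupling in which zerovalent palladium inserts into the C–I bond much faster than into C–Br or C–Cl, so that a triphenylphosphine catalyst and about one equivalent of 7 should benzylate C6 only, the ester being inert to organozinc.

Step 7
Reactants: 8 methyl 3-(benzyloxy)-6-[4-(benzyloxy)benzyl]-4-bromo-2-chloro-5-methoxybenzoate; 7 [4-(benzyloxy)benzyl]zinc chloride
Product: 9 methyl 3-(benzyloxy)-4,6-bis[4-(benzyloxy)benzyl]-2-chloro-5-methoxybenzoate
Conditions: 7 (1.3 equiv), Pd(OAc)2 (5 mol %), SPhos (10 mol %), THF, 40 °C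
Reagents that add atoms: none
Why: Negishi coupling at the C4–Br bond flanked by two alkoxy groups, for which the SPhos-ligated catalyst should be active enough at 40 °C while the aryl chloride reacts more slowly, and any coupling at C–Cl would only lead on to 10.

Step 8
Reactants: 9 methyl 3-(benzyloxy)-4,6-bis[4-(benzyloxy)benzyl]-2-chloro-5-methoxybenzoate; 7 [4-(benzyloxy)benzyl]zinc chloride
Product: 10 methyl 3-(benzyloxy)-2,4,6-tris[4-(benzyloxy)benzyl]-5-methoxybenzoate
Conditions: 7 (2.0 equiv), Pd2(dba)3 (2.5 mol %), XPhos (10 mol %), THF, 65 °C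
Reagents that add atoms: none
Why: Negishi coupling of a di-ortho-substituted aryl chloride, which the bulky electron-rich XPhos ligand makes possible and the ortho ester assists by lowering the electron density at C2, while the benzylzinc has no β-hydrogen to divert the cycle.

Step 9
Reactants: 10 methyl 3-(benzyloxy)-2,4,6-tris[4-(benzyloxy)benzyl]-5-methoxybenzoate
Product: 11 {3-(benzyloxy)-2,4,6-tris[4-(benzyloxy)benzyl]-5-methoxyphenyl}methanol
Conditions: LiAlH4, THF, 0 °C → reflux; aqueous NaOH work-up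
Reagents that add atoms: none
Why: LiAlH4 reduces even 2,6-disubstituted benzoates to benzylic alcohols and leaves aryl and benzyl ethers untouched.

Step 10
Reactants: 11 {3-(benzyloxy)-2,4,6-tris[4-(benzyloxy)benzyl]-5-methoxyphenyl}methanol
Product: 12 1-(benzyloxy)-3-(bromomethyl)-2,4,6-tris[4-(benzyloxy)benzyl]-5-methoxybenzene
Conditions: CBr4, PPh3, CH2Cl2, 0 °C → rt
Reagents that add atoms: carbon tetrabromide, BrC(Br)(Br)Br
Why: The Appel reaction converts the primary benzylic alcohol to the bromide under neutral conditions, and the CH2Br, being meta to both alkoxy groups, should not ionise.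

Step 11
Reactants: 12 1-(benzyloxy)-3-(bromomethyl)-2,4,6-tris[4-(benzyloxy)benzyl]-5-methoxybenzene; 13 1-(trimethylsilyl)propyne
Product: 15 (4-{3-(benzyloxy)-2,4,6-tris[4-(benzyloxy)benzyl]-5-methoxyphenyl}but-1-yn-1-yl)trimethylsilane, via 3-lithio-1-(trimethylsilyl)propyne 14 (not isolated)
Conditions: 13 (1.3 equiv), n-BuLi (1.2 equiv), THF, −78 °C; then 12, −78 → 0 °C
Reagents that add atoms: none
Why: SN2 alkylation of the benzylic bromide by the silyl-stabilised propargyl lithium, whose C-silyl group directs bond formation to the propargylic terminus so that the alkyne and not the allene results.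

Step 12
Reactants: 15 (4-{3-(benzyloxy)-2,4,6-tris[4-(benzyloxy)benzyl]-5-methoxyphenyl}but-1-yn-1-yl)trimethylsilane
Product: 16 1-(benzyloxy)-3-(but-3-yn-1-yl)-2,4,6-tris[4-(benzyloxy)benzyl]-5-methoxybenzene
Conditions: K2CO3 (cat.), MeOH/THF, rt
Reagents that add atoms: none
Why: Carbonate-catalysed methanolysis cleaves the alkynyl C–Si bond selectively and nothing else in the molecule is base-labile.

Step 13
Reactants: 16 1-(benzyloxy)-3-(but-3-yn-1-yl)-2,4,6-tris[4-(benzyloxy)benzyl]-5-methoxybenzene; 17 4-(benzyloxy)benzoyl chloride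
Product: 18 1-[4-(benzyloxy)phenyl]-5-{3-(benzyloxy)-2,4,6-tris[4-(benzyloxy)benzyl]-5-methoxyphenyl}pent-2-yn-1-one
Conditions: PdCl2(PPh3)2 (2 mol %), CuI (copper iodide, 4 mol %), Et3N (1.2 equiv), THF, rt
Reagents that add atoms: none
Why: Acyl Sonogashira coupling of a terminal alkyne with an aroyl chloride gives the ynone directly at the ketone oxidation level, so no carbinol oxidation is needed.

Step 14
Reactants: 18 1-[4-(benzyloxy)phenyl]-5-{3-(benzyloxy)-2,4,6-tris[4-(benzyloxy)benzyl]-5-methoxyphenyl}pent-2-yn-1-one; 19 (E)-1-methoxy-3-(trimethylsilyloxy)buta-1,3-diene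
Product: 22 [4-(benzyloxy)phenyl][2-(2-{3-(benzyloxy)-2,4,6-tris[4-(benzyloxy)benzyl]-5-methoxyphenyl}ethyl)-4-hydroxyphenyl]methanone, via methoxy silyloxy cyclohexadiene cycloadduct 20 (not isolated), via aryl trimethylsilyl ether 21 (not isolated)
Conditions: 19 (4 equiv), toluene, 110 °C, sealed tube, Ar; then 1 M HCl, THF, rt
Reagents that add atoms: none
Why: The electron-rich diene 19 and the electron-poor C≡C of ynone 18 combine in a thermal, normal-electron-demand [4+2] cycloaddition, the closest known reaction type being the Danishefsky diene–acetylenic ketone benzannulation that gives 4-acylphenols. Ring B is closed by this intermolecular Diels–Alder reaction as a six-membered carbocycle, the bonds C1′–C2′ and C5′–C6′ forming in the same step to give the 1,4-cyclohexadiene 20. 1,4-Elimination of methanol from 20 (the C5′ OMe and a C2′ H) aromatises the ring to silyl ether 21, and dilute acid cleaves the O–Si bond to free the C3′ phenol; should hydrolysis come first, the β-methoxy ketone loses methanol and tautomerises to the same phenol. No stereocentre is left, since the single C5′ centre of 20 is racemic and is destroyed on aromatisation. The step needs regioselectivity and chemoselectivity: the CH2 terminus of 19 (largest HOMO coefficient) bonds to the ynone β-carbon (largest LUMO coefficient), which places the aroyl group para to the new OH and ortho to the bridge, and in the absence of a Lewis acid the aryl ketone C=O should not compete as a heterodienophile.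

Step 15
Reactants: 22 [4-(benzyloxy)phenyl][2-(2-{3-(benzyloxy)-2,4,6-tris[4-(benzyloxy)benzyl]-5-methoxyphenyl}ethyl)-4-hydroxyphenyl]methanone
Product: 23 4-{[4-(benzyloxy)phenyl](hydroxy)methyl}-3-(2-{3-(benzyloxy)-2,4,6-tris[4-(benzyloxy)benzyl]-5-methoxyphenyl}ethyl)phenol (racemic)
Conditions: NaBH4 (5 equiv), THF/MeOH, 0 °C → rt; pH 7 work-up, crude taken on
Reagents that add atoms: none
Why: Borohydride reduction of the diaryl ketone gives the carbinol, with excess hydride offsetting deactivation by the para-phenoxide; the new centre is formed racemic on purpose because the next step removes it.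

Step 16
Reactants: 23 4-{[4-(benzyloxy)phenyl](hydroxy)methyl}-3-(2-{3-(benzyloxy)-2,4,6-tris[4-(benzyloxy)benzyl]-5-methoxyphenyl}ethyl)phenol
Product: 24 bleochrin B, 4-(4-hydroxybenzyl)-3-{2-[3-hydroxy-2,4,6-tris(4-hydroxybenzyl)-5-methoxyphenyl]ethyl}phenol
Conditions: H2 (1 atm), 10 % Pd/C, EtOAc/MeOH, AcOH (cat.), rt
Reagents that add atoms: none
Why: Palladium-catalysed hydrogenolysis cleaves the five O-benzyl ethers and the doubly benzylic, para-oxygenated C–OH bond in one operation, while the diarylmethane C–C bonds and the aromatic rings are inert at 1 atm.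

**Compound list**

1 | methyl 4-bromo-3,5-dihydroxybenzoate | COC(=O)c1cc(O)c(Br)c(O)c1 | starting material
2 | methyl 4-bromo-3-hydroxy-5-methoxybenzoate | COC(=O)c1cc(O)c(Br)c(OC)c1 | intermediate
3 | methyl 4-bromo-2-chloro-3-hydroxy-5-methoxybenzoate | COC(=O)c1c(Cl)c(O)c(Br)c(OC)c1 | intermediate
4 | methyl 4-bromo-2-chloro-3-hydroxy-6-iodo-5-methoxybenzoate | COC(=O)c1c(Cl)c(O)c(Br)c(OC)c1I | intermediate
5 | methyl 3-(benzyloxy)-4-bromo-2-chloro-6-iodo-5-methoxybenzoate | COC(=O)c1c(Cl)c(OCc2ccccc2)c(Br)c(OC)c1I | intermediate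
6 | 4-(benzyloxy)benzyl chloride | ClCc1ccc(OCc2ccccc2)cc1 | starting material
7 | [4-(benzyloxy)benzyl]zinc chloride | Cl[Zn]Cc1ccc(OCc2ccccc2)cc1 | intermediate
8 | methyl 3-(benzyloxy)-6-[4-(benzyloxy)benzyl]-4-bromo-2-chloro-5-methoxybenzoate | COC(=O)c1c(Cl)c(OCc2ccccc2)c(Br)c(OC)c1Cc1ccc(OCc2ccccc2)cc1 | intermediate
9 | methyl 3-(benzyloxy)-4,6-bis[4-(benzyloxy)benzyl]-2-chloro-5-methoxybenzoate | COC(=O)c1c(Cl)c(OCc2ccccc2)c(Cc2ccc(OCc3ccccc3)cc2)c(OC)c1Cc1ccc(OCc2ccccc2)cc1 | intermediate
10 | methyl 3-(benzyloxy)-2,4,6-tris[4-(benzyloxy)benzyl]-5-methoxybenzoate | COC(=O)c1c(Cc2ccc(OCc3ccccc3)cc2)c(OCc2ccccc2)c(Cc2ccc(OCc3ccccc3)cc2)c(OC)c1Cc1ccc(OCc2ccccc2)cc1 | intermediate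
11 | {3-(benzyloxy)-2,4,6-tris[4-(benzyloxy)benzyl]-5-methoxyphenyl}methanol | OCc1c(Cc2ccc(OCc3ccccc3)cc2)c(OCc2ccccc2)c(Cc2ccc(OCc3ccccc3)cc2)c(OC)c1Cc1ccc(OCc2ccccc2)cc1 | intermediate
12 | 1-(benzyloxy)-3-(bromomethyl)-2,4,6-tris[4-(benzyloxy)benzyl]-5-methoxybenzene | BrCc1c(Cc2ccc(OCc3ccccc3)cc2)c(OCc2ccccc2)c(Cc2ccc(OCc3ccccc3)cc2)c(OC)c1Cc1ccc(OCc2ccccc2)cc1 | intermediate
13 | 1-(trimethylsilyl)propyne | CC#C[Si](C)(C)C | starting material
14 | 3-lithio-1-(trimethylsilyl)propyne | [Li]CC#C[Si](C)(C)C | intermediate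
15 | (4-{3-(benzyloxy)-2,4,6-tris[4-(benzyloxy)benzyl]-5-methoxyphenyl}but-1-yn-1-yl)trimethylsilane | C[Si](C)(C)C#CCCc1c(Cc2ccc(OCc3ccccc3)cc2)c(OCc2ccccc2)c(Cc2ccc(OCc3ccccc3)cc2)c(OC)c1Cc1ccc(OCc2ccccc2)cc1 | intermediate
16 | 1-(benzyloxy)-3-(but-3-yn-1-yl)-2,4,6-tris[4-(benzyloxy)benzyl]-5-methoxybenzene | C#CCCc1c(Cc2ccc(OCc3ccccc3)cc2)c(OCc2ccccc2)c(Cc2ccc(OCc3ccccc3)cc2)c(OC)c1Cc1ccc(OCc2ccccc2)cc1 | intermediate
17 | 4-(benzyloxy)benzoyl chloride | O=C(Cl)c1ccc(OCc2ccccc2)cc1 | starting material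
18 | 1-[4-(benzyloxy)phenyl]-5-{3-(benzyloxy)-2,4,6-tris[4-(benzyloxy)benzyl]-5-methoxyphenyl}pent-2-yn-1-one | COc1c(Cc2ccc(OCc3ccccc3)cc2)c(OCc2ccccc2)c(Cc2ccc(OCc3ccccc3)cc2)c(CCC#CC(=O)c2ccc(OCc3ccccc3)cc2)c1Cc1ccc(OCc2ccccc2)cc1 | intermediate
19 | (E)-1-methoxy-3-(trimethylsilyloxy)buta-1,3-diene | CO/C=C/C(=C)O[Si](C)(C)C | starting material
20 | [4-(benzyloxy)phenyl][2-(2-{3-(benzyloxy)-2,4,6-tris[4-(benzyloxy)benzyl]-5-methoxyphenyl}ethyl)-6-methoxy-4-(trimethylsilyloxy)cyclohexa-1,4-dien-1-yl]methanone (racemic) | COC1C=C(O[Si](C)(C)C)CC(CCc2c(Cc3ccc(OCc4ccccc4)cc3)c(OCc3ccccc3)c(Cc3ccc(OCc4ccccc4)cc3)c(OC)c2Cc2ccc(OCc3ccccc3)cc2)=C1C(=O)c1ccc(OCc2ccccc2)cc1 | intermediate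
21 | [4-(benzyloxy)phenyl][2-(2-{3-(benzyloxy)-2,4,6-tris[4-(benzyloxy)benzyl]-5-methoxyphenyl}ethyl)-4-(trimethylsilyloxy)phenyl]methanone | C[Si](C)(C)Oc1ccc(C(=O)c2ccc(OCc3ccccc3)cc2)c(CCc2c(Cc3ccc(OCc4ccccc4)cc3)c(OCc3ccccc3)c(Cc3ccc(OCc4ccccc4)cc3)c(OC)c2Cc2ccc(OCc3ccccc3)cc2)c1 | intermediate
22 | [4-(benzyloxy)phenyl][2-(2-{3-(benzyloxy)-2,4,6-tris[4-(benzyloxy)benzyl]-5-methoxyphenyl}ethyl)-4-hydroxyphenyl]methanone | COc1c(Cc2ccc(OCc3ccccc3)cc2)c(OCc2ccccc2)c(Cc2ccc(OCc3ccccc3)cc2)c(CCc2cc(O)ccc2C(=O)c2ccc(OCc3ccccc3)cc2)c1Cc1ccc(OCc2ccccc2)cc1 | intermediate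
23 | 4-{[4-(benzyloxy)phenyl](hydroxy)methyl}-3-(2-{3-(benzyloxy)-2,4,6-tris[4-(benzyloxy)benzyl]-5-methoxyphenyl}ethyl)phenol (racemic) | COc1c(Cc2ccc(OCc3ccccc3)cc2)c(OCc2ccccc2)c(Cc2ccc(OCc3ccccc3)cc2)c(CCc2cc(O)ccc2C(O)c2ccc(OCc3ccccc3)cc2)c1Cc1ccc(OCc2ccccc2)cc1 | intermediate
24 | bleochrin B | COc1c(Cc2ccc(O)cc2)c(O)c(Cc2ccc(O)cc2)c(CCc2cc(O)ccc2Cc2ccc(O)cc2)c1Cc1ccc(O)cc1 | target

**Step count and risk**

Total step count: 16. Longest linear sequence: 15 steps (steps 1 to 4 and 6 to 16, from methyl 4-bromo-3,5-dihydroxybenzoate); step 5 is a one-step side branch.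

The three steps most likely to fail, in order of risk:

Step 14. The β-alkyl aryl ynone may add so slowly that the diene is lost to thermal oligomerisation and adventitious desilylation before it reacts, and at long reaction times hetero-cycloaddition at the ketone could begin to compete. The fallback sets out from 18 and changes the diene class and the aromatisation mode. The far more nucleophilic amino-siloxy diene (E)-1-(dimethylamino)-3-(tert-butyldimethylsilyloxy)buta-1,3-diene (purchased, CN(C)/C=C/C(=C)O[Si](C)(C)C(C)(C)C) should add to the ynone in toluene at 25 to 60 °C with the same orientation. This would give [4-(benzyloxy)phenyl][2-(2-{3-(benzyloxy)-2,4,6-tris[4-(benzyloxy)benzyl]-5-methoxyphenyl}ethyl)-4-(tert-butyldimethylsilyloxy)-6-(dimethylamino)cyclohexa-1,4-dien-1-yl]methanone F1. Brief exposure to AcOH or silica should expel dimethylamine and aromatise it to [4-(benzyloxy)phenyl][2-(2-{3-(benzyloxy)-2,4,6-tris[4-(benzyloxy)benzyl]-5-methoxyphenyl}ethyl)-4-(tert-butyldimethylsilyloxy)phenyl]methanone F2. Methanolysis of this para-acyl aryl silyl ether (K2CO3, MeOH/THF, rt) then rejoins the route at 22.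

Step 8. Oxidative addition into the C–Cl bond of the pentasubstituted, electron-rich ring may be too slow, so that the catalyst decays and 7 is lost to homocoupling and protonation before the third benzyl group is in place. The fallback sets out from 2 and gives up the graded halides, so that no aryl chloride has to be coupled. Bromination of 2 at both free ring positions (Br2, 2.2 equiv, AcOH, rt → 50 °C) should give methyl 2,4,6-tribromo-3-hydroxy-5-methoxybenzoate F3. O-Benzylation (BnBr, K2CO3, DMF, 50 °C) should then give methyl 3-(benzyloxy)-2,4,6-tribromo-5-methoxybenzoate F4. Exhaustive Negishi coupling of the three C–Br bonds of F4 with an excess of 7 (4.5 equiv, Pd(OAc)2, SPhos, THF, 25 → 60 °C) rejoins the route at 10; steps 2 to 4 and 6 to 8 are then not needed.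

Step 15. Hydride delivery may be sluggish to a ketone that is deactivated as its para-phenoxide and by two donor rings, and the p-hydroxybenzhydrol may ionise during work-up and alkylate the electron-rich rings. The fallback sets out from 22 and replaces nucleophilic hydride by ionic hydrogenation, which works best on exactly such donor-substituted diaryl ketones. Et3SiH (3 equiv) with CF3CO2H in CH2Cl2 at 0 °C → rt should take the C=O directly to CH2 and give 4-[4-(benzyloxy)benzyl]-3-(2-{3-(benzyloxy)-2,4,6-tris[4-(benzyloxy)benzyl]-5-methoxyphenyl}ethyl)phenol F5. Partial loss of O-benzyl groups in acid would be harmless here. Hydrogenolysis of F5 under the conditions of step 16 returns to the route at 24.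

**Further compounds**

F1 | step 14 | [4-(benzyloxy)phenyl][2-(2-{3-(benzyloxy)-2,4,6-tris[4-(benzyloxy)benzyl]-5-methoxyphenyl}ethyl)-4-(tert-butyldimethylsilyloxy)-6-(dimethylamino)cyclohexa-1,4-dien-1-yl]methanone (racemic) | CN(C)C1C=C(O[Si](C)(C)C(C)(C)C)CC(CCc2c(Cc3ccc(OCc4ccccc4)cc3)c(OCc3ccccc3)c(Cc3ccc(OCc4ccccc4)cc3)c(OC)c2Cc2ccc(OCc3ccccc3)cc2)=C1C(=O)c1ccc(OCc2ccccc2)cc1
F2 | step 14 | [4-(benzyloxy)phenyl][2-(2-{3-(benzyloxy)-2,4,6-tris[4-(benzyloxy)benzyl]-5-methoxyphenyl}ethyl)-4-(tert-butyldimethylsilyloxy)phenyl]methanone | CC(C)(C)[Si](C)(C)Oc1ccc(C(=O)c2ccc(OCc3ccccc3)cc2)c(CCc2c(Cc3ccc(OCc4ccccc4)cc3)c(OCc3ccccc3)c(Cc3ccc(OCc4ccccc4)cc3)c(OC)c2Cc2ccc(OCc3ccccc3)cc2)c1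
F3 | step 8 | methyl 2,4,6-tribromo-3-hydroxy-5-methoxybenzoate | COC(=O)c1c(Br)c(O)c(Br)c(OC)c1Br
F4 | step 8 | methyl 3-(benzyloxy)-2,4,6-tribromo-5-methoxybenzoate | COC(=O)c1c(Br)c(OCc2ccccc2)c(Br)c(OC)c1Br
F5 | step 15 | 4-[4-(benzyloxy)benzyl]-3-(2-{3-(benzyloxy)-2,4,6-tris[4-(benzyloxy)benzyl]-5-methoxyphenyl}ethyl)phenol | COc1c(Cc2ccc(OCc3ccccc3)cc2)c(OCc2ccccc2)c(Cc2ccc(OCc3ccccc3)cc2)c(CCc2cc(O)ccc2Cc2ccc(OCc3ccccc3)cc2)c1Cc1ccc(OCc2ccccc2)cc1
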